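**Retrosynthetic overview**

- The strategy rests on ring C, the γ-pyranone of the isoflavone. C4 and C3 (C3 carrying ring B) are an arylacetyl unit, C2 is one formyl-level carbon, and the ring is joined to the resorcinol-derived ring A through C4a and O1.
- Key disconnection: C4–C4a, C2–C3 and O1–C2 are cut together, giving resorcinol, 2,4,5-trimethoxyphenylacetic acid and DMF, which are assembled in one pot to 7-hydroxy-3-(2,4,5-trimethoxyphenyl)chromen-4-one.
- The C8 side chain comes from the 7-O-allyl ether by aromatic Claisen rearrangement. After O-methylation at O7, cross-metathesis with 2-methylbut-2-ene turns allyl into prenyl.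
- Ring order: rings A and B are bought, and ring C is the only ring formed (step 1). The acid-sensitive prenyl group is completed last.

Key step: step 1

Remark on the chemistry: the target has no stereogenic centre and no stereogenic double bond (the prenyl alkene ends in two identical methyl groups), so the SMILES describes one achiral compound and no stereocontrol is needed. 2,4,5-Trimethoxyphenylacetic acid is taken as a catalogue compound.

**Route**

Step 1
Reactants: 1 resorcinol; 2 2,4,5-trimethoxyphenylacetic acid; 3 N,N-dimethylformamide
Product: 7 7-hydroxy-3-(2,4,5-trimethoxyphenyl)chromen-4-one, via deoxybenzoin 4 (not isolated), via enaminone 5 (not isolated), via aminal 6 (not isolated)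
Conditions: 1 (slight excess), BF3·OEt2 (neat, as solvent and Lewis acid), 85 °C, N2; cool, then DMF, MsCl, 50 → 70 °C; pour into cold aq. NaOAc
Reagents that add atoms: N,N-dimethylformamide, CN(C)C=O
Why: BF3 activates the carboxylic acid for Friedel–Crafts C-acylation of resorcinol at C4, giving deoxybenzoin 4 held as its O,O-difluoroboron chelate (C4–C4a bond); the enolised methylene of this chelate then adds to the chloroiminium-type reagent formed from DMF and MsCl to give the enaminone/iminium 5 (C2–C3 bond). The ortho-phenol oxygen closes onto the exocyclic iminium carbon in a 6-exo-trig mode (O1–C2 bond) to aminal 6, and β-elimination of dimethylamine gives the aromatic γ-pyranone. The closest known reaction type is the one-pot deoxybenzoin formation and Vilsmeier-type formylative cyclisation of phenols with arylacetic acids to isoflavones. No stereocentre survives, because C2 and C3 of 6 become sp2 on elimination. The step needs a single acylation at C4 of resorcinol and formylation at the ketone methylene rather than on an arene: C4 is para to one hydroxyl, ortho to the other and unhindered, the chelated aryl ketone deactivates ring A against a second acylation, and the most nucleophilic position of the trimethoxyphenyl ring is already occupied by the benzylic carbon while the boron enolate is the strongest carbon nucleophile present. Resorcinol is used in slight excess so that the electron-rich arylacetic acid acylates it and not itself.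

Step 2
Reactants: 7 7-hydroxy-3-(2,4,5-trimethoxyphenyl)chromen-4-one; 8 allyl bromide
Product: 9 7-(allyloxy)-3-(2,4,5-trimethoxyphenyl)chromen-4-one
Conditions: allyl bromide, K2CO3, acetone, reflux
Reagents that add atoms: allyl bromide, C=CCBr
Why: Williamson ether synthesis; the 7-hydroxyl is the only acidic group (a vinylogous acid through the C4 carbonyl), and its phenoxide should displace bromide from the allylic halide cleanly under conditions that leave the pyranone ring intact.

Step 3
Reactants: 9 7-(allyloxy)-3-(2,4,5-trimethoxyphenyl)chromen-4-one
Product: 11 8-allyl-7-hydroxy-3-(2,4,5-trimethoxyphenyl)chromen-4-one, via dienone 10 (not isolated)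
Conditions: N,N-diethylaniline, 200–210 °C, N2
Reagents that add atoms: none
Why: Aromatic Claisen rearrangement ([3,3]-sigmatropic shift) followed by tautomerisation; migration to C8 should be preferred over C6 because only the C8 dienone 10 keeps the C4a=C8a bond and hence the intact γ-pyranone (bond fixation, as in 7-allyloxychromones and 7-allyloxycoumarins).

Step 4
Reactants: 11 8-allyl-7-hydroxy-3-(2,4,5-trimethoxyphenyl)chromen-4-one; 12 iodomethane
Product: 13 8-allyl-7-methoxy-3-(2,4,5-trimethoxyphenyl)chromen-4-one
Conditions: MeI, K2CO3, acetone, reflux
Reagents that add atoms: iodomethane, CI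
Why: Williamson O-methylation of the only free phenol; capping it before the metathesis removes the ortho-allyl/prenyl phenol that could otherwise cyclise onto the side chain.

Step 5
Reactants: 13 8-allyl-7-methoxy-3-(2,4,5-trimethoxyphenyl)chromen-4-one; 14 2-methylbut-2-ene
Product: 15 prebarbigerone, 7-methoxy-8-(3-methylbut-2-enyl)-3-(2,4,5-trimethoxyphenyl)chromen-4-one
Conditions: Grubbs II (5 mol%), 2-methylbut-2-ene (large excess), CH2Cl2, 40 °C, sealed tube
Reagents that add atoms: 2-methylbut-2-ene, CC=C(C)C
Why: Olefin cross-metathesis of a terminal allylarene with excess trisubstituted alkene should give the prenyl group with release of propene; the electron-poor trisubstituted C2=C3 bond of the chromone does not take part, and the new alkene has no geometry to control.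

**Compound list**

1 | resorcinol | Oc1cccc(O)c1 | starting material
2 | 2,4,5-trimethoxyphenylacetic acid | COc1cc(OC)c(CC(=O)O)cc1OC | starting material
3 | N,N-dimethylformamide | CN(C)C=O | starting material
4 | 1-(2,4-dihydroxyphenyl)-2-(2,4,5-trimethoxyphenyl)ethanone (deoxybenzoin, present in the flask as its difluoroboron chelate) | COc1cc(OC)c(CC(=O)c2ccc(O)cc2O)cc1OC | intermediate
5 | 1-(2,4-dihydroxyphenyl)-3-(dimethylamino)-2-(2,4,5-trimethoxyphenyl)prop-2-en-1-one (enaminone, labile C=C geometry, iminium form reacts on) | COc1cc(OC)c(C(=CN(C)C)C(=O)c2ccc(O)cc2O)cc1OC | intermediate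
6 | 2-(dimethylamino)-7-hydroxy-3-(2,4,5-trimethoxyphenyl)chroman-4-one (aminal, transient, configuration at C2 and C3 not defined) | COc1cc(OC)c(C2C(N(C)C)Oc3cc(O)ccc3C2=O)cc1OC | intermediate
7 | 7-hydroxy-3-(2,4,5-trimethoxyphenyl)chromen-4-one | COc1cc(OC)c(-c2coc3cc(O)ccc3c2=O)cc1OC | intermediate
8 | allyl bromide | C=CCBr | starting material
9 | 7-(allyloxy)-3-(2,4,5-trimethoxyphenyl)chromen-4-one | COc1cc(OC)c(-c2coc3cc(OCC=C)ccc3c2=O)cc1OC | intermediate
10 | 8-allyl-3-(2,4,5-trimethoxyphenyl)-8H-chromene-4,7-dione (Claisen dienone, racemic at C8, transient) | C=CCC1C(=O)C=CC2=C1OC=C(c1cc(OC)c(OC)cc1OC)C2=O | intermediate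
11 | 8-allyl-7-hydroxy-3-(2,4,5-trimethoxyphenyl)chromen-4-one | COc1cc(OC)c(-c2coc3c(CC=C)c(O)ccc3c2=O)cc1OC | intermediate
12 | iodomethane | CI | starting material
13 | 8-allyl-7-methoxy-3-(2,4,5-trimethoxyphenyl)chromen-4-one | COc1cc(OC)c(-c2coc3c(CC=C)c(OC)ccc3c2=O)cc1OC | intermediate
14 | 2-methylbut-2-ene | CC=C(C)C | starting material
15 | prebarbigerone, 7-methoxy-8-(3-methylbut-2-enyl)-3-(2,4,5-trimethoxyphenyl)chromen-4-one | COc1cc(OC)c(-c2coc3c(CC=C(C)C)c(OC)ccc3c2=O)cc1OC | target

**Step count**

Total steps: 5. Longest linear sequence: 5 steps (1 → 7 → 9 → 11 → 13 → 15).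

**Steps most likely to fail, with fallbacks**

Step 1 (key step). In the hot Lewis-acid stage the electron-rich arylacetic acid may acylate itself or lose a methyl ether. In the second stage, formylation may stray onto an aromatic ring or the ring closure may stop short. The fallback sets out from resorcinol 1 and returns to the route at 7. A Hoesch reaction of 1 with purchased 2,4,5-trimethoxyphenylacetonitrile F1 (ZnCl2, HCl gas, Et2O, 0 °C) should give 1-(2,4-dihydroxyphenyl)-2-(2,4,5-trimethoxyphenyl)ethan-1-iminium chloride F2. Hot water hydrolyses this to the deoxybenzoin 4, which is now isolated and purified. Heating 4 with N,N-dimethylformamide dimethyl acetal (THF, reflux) then supplies C2 and closes the pyranone through 5 and 6 to 7 without any Lewis acid or sulfonyl chloride.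

Step 3. The allyl group may migrate in part to C6, and at 200 °C the ortho-allylphenol may cyclise onto its own double bond or the material may decompose. The fallback sets out from 7 and returns to the route at 13, replacing the sigmatropic shift by halogenation and cross-coupling. Iodination of 7 with N-iodosuccinimide (DMF, 0 °C to rt) is expected at C8, the position activated by the 7-hydroxyl and favoured by the same bond fixation, giving 7-hydroxy-8-iodo-3-(2,4,5-trimethoxyphenyl)chromen-4-one F3. O-Methylation (MeI, K2CO3, acetone) gives 8-iodo-7-methoxy-3-(2,4,5-trimethoxyphenyl)chromen-4-one F4. Stille coupling of F4 with allyltributylstannane (Pd(PPh3)4, toluene, 100 °C) should then deliver 13.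

Step 5. Ruthenium hydride species may move the allyl double bond into conjugation with ring A, and the metathesis may stall at the but-2-enyl stage or give the homodimer. The fallback sets out from 13 and returns to the route at the target 15 by cleavage and olefination. Lemieux–Johnson oxidation of 13 (cat. OsO4, NaIO4, 2,6-lutidine, dioxane–water) should cleave only the terminal alkene to 2-[7-methoxy-4-oxo-3-(2,4,5-trimethoxyphenyl)chromen-8-yl]acetaldehyde F5. Wittig reaction of F5 with isopropylidenetriphenylphosphorane (from isopropyltriphenylphosphonium iodide and n-BuLi, THF, −78 → 0 °C) then gives 15.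

**Further compounds**

F1 | step 1 | 2,4,5-trimethoxyphenylacetonitrile (purchased reagent of the fallback) | COc1cc(OC)c(CC#N)cc1OC
F2 | step 1 | 1-(2,4-dihydroxyphenyl)-2-(2,4,5-trimethoxyphenyl)ethan-1-iminium chloride | COc1cc(OC)c(CC(=[NH2+])c2ccc(O)cc2O)cc1OC.[Cl-]
F3 | step 3 | 7-hydroxy-8-iodo-3-(2,4,5-trimethoxyphenyl)chromen-4-one | COc1cc(OC)c(-c2coc3c(I)c(O)ccc3c2=O)cc1OC
F4 | step 3 | 8-iodo-7-methoxy-3-(2,4,5-trimethoxyphenyl)chromen-4-one | COc1cc(OC)c(-c2coc3c(I)c(OC)ccc3c2=O)cc1OC
F5 | step 5 | 2-[7-methoxy-4-oxo-3-(2,4,5-trimethoxyphenyl)chromen-8-yl]acetaldehyde | COc1cc(OC)c(-c2coc3c(CC=O)c(OC)ccc3c2=O)cc1OC
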